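The readings were generated by integration for an exercise; noise was put on by code.

The leftover comes first: red's last two readings of target, 7.5% and 7.8%, lie below the 10.0% it showed at 2.00 h.

in all of them: substrate 21 mM

| run | free catalyst | remark | time |
|---|---|---|---|
| red | 0.21 mM | the very flask that is asked about, followed so far |  |
| amber | 0.14 mM | run made earlier |  |
| flask | 0.21 mM |  | 5.0 d |

- red (time / h: target / %): 0.417: 7.1; 0.833: 9.6; 2.00: 10.0; 4.00: 9.1; 8.00: 8.0; 15.0: 7.5; 40.0: 7.8
- amber (time / h: target / %): 0.500: 5.2; 1.00: 8.9; 2.00: 9.5; 5.00: 7.6; 10.0: 6.4; 20.0: 6.5; 50.0: 6.2

(scatter of a reading: 0.5 percentage points)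

- time, not beyond 5.0 d, at which the flask holds most target
- the amount of target, in percent of the substrate charged, at that time
- earliest time at which at least nineteen twentieths of that best amount are there
- latest time at which they still are, in d

*Where does the most target stand?* Early, on the hump. Red's tail stays flat and lower, and amber's does too, ending at 6.2% after 9.5% at its highest reading.

*What can be frozen to time that hump?* The free catalyst. If it stays near its charge early on, I can treat the catalysed early steps as pseudo-first-order and let each flask's clock run on catalyst multiplied by time. Amber gives 0.280 mM·h for θ, the hump exposure, which is the free catalyst charged multiplied by the time of the highest reading.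

*Is that clock honest?* Red's climb to its first reading is 1.64 times as steep as amber's, and the catalyst ratio is 1.50, so the two roughly keep step. The weak spot is that amber's readings are coarse, with the next ones at 1.00 h and 5.00 h, so θ is rough.

*And for this flask?* My reckoning divides θ by red's catalyst and gets 1.33 h, which is 0.0556 d.

The forecast puts the most target on the early hump, since “nothing suggests a late climb past the early peak”. It says 0.06 d (range 0.04 d to 0.085 d), with 10.2% of target, and a window from 0.88 h to 0.11 d. My time is earlier than its time.

The flask peaks at 0.0648 d with 10.2%, and its window runs from 0.964 h to 0.115 d. At that peak it still holds 77.3% of its free catalyst. The time from θ came out earlier than the peak, yet it falls inside the window.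

    isomer of the product A + free catalyst ⇌ isomer of the product B + free catalyst, rate k1*[free catalyst]*[isomer of the product A] forward; the back reaction follows from the equilibrium constant (K = 1.33, k = 0.105 M⁻¹ s⁻¹)
    target + free catalyst ⇌ isomer of the product A + free catalyst, rate k2*[free catalyst]*[target] forward; the back reaction follows from the equilibrium constant (K = 1.51, k = 0.575 M⁻¹ s⁻¹)
    free catalyst → spent catalyst (k = 4.59 × 10⁻⁵ s⁻¹)
    substrate + free catalyst ⇌ target + free catalyst, rate k4*[substrate]*[free catalyst] forward; the back reaction follows from the equilibrium constant (K = 0.898, k = 0.340 M⁻¹ s⁻¹)
    substrate ⇌ dormant form (K = 23.0, k = 1.07 × 10⁻⁴ s⁻¹)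
    isomer of the product B + free catalyst ⇌ substrate + free catalyst, rate k6*[free catalyst]*[isomer of the product B] forward; the back reaction follows from the equilibrium constant (k = 0.570 M⁻¹ s⁻¹)

For the neighbour flask with 0.052 mM of free catalyst, θ, with that catalyst taken as frozen at its charge, puts the hump at 5.38 h. The computed neighbour reaches a best of 6.02% and holds 4.85% of target at 5.00 d; θ gives a time, not that height.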